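**Plan**

- Units: 1 = the 7-hydroxy dihydrobenzofuran (benzo ring A), 2 = the central dihydrobenzofuran (ring B), 3 = the 6-hydroxy dihydrobenzofuran (ring C); each is numbered O1, C2, C3, C3a, C4–C7, C7a. After removal of nine O-alkyl groups, the first cut is the bond from C5 of unit 1 to the E-alkene (Suzuki–Miyaura), giving a west aryl chloride and an east (E)-alkenylboronate.
- West: the aryl ring on C3 of unit 1 has its two oxygens meta to each other, a hydrogen between them and C3 meta to both. A 3-substituted cyclobutenone and an alkoxyacetylene give exactly this 1,3,5-pattern, so the ring is cut at the two bonds flanking its C(H)–C(O) pair and traced to a cyclobutenone on C3 plus ethoxyacetylene.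
- The cyclobutenone comes from a C3 alkyne and dichloroketene, the alkyne from a trans 3-ester, the ester from oxidative ring contraction of a (2S)-flavanone, and the flavanone from a chromone and an arylboronic acid.
- East: each furan ring is cut at C2–C3 (rhodium carbene insertion into an ArCH2–O C–H bond) and at the bond from C3 to its aryl group (aryl metal plus aldehyde, then oxidation); unit 3 is built first, then unit 2 on its C4.
- Forward: pyranone, flavanone, furan ring of unit 1, cyclobutenone, new resorcinol ring; separately furan ring of unit 3, furan ring of unit 2, alkenylboronate; then coupling and dealkylation.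
- Stereochemistry: C2 of unit 1 by ligand-controlled Pd conjugate addition, C3 of unit 1 trans through the ring contraction; C3 of units 3 and 2 by enantiomeric dirhodium catalysts, their C2 by acid equilibration to trans; the E alkene by a Heck reaction and a stereoretentive coupling.

Key step: step 8

Assumption: (R)-t-BuPyOx (4-tert-butyl-2-(pyridin-2-yl)-4,5-dihydrooxazole) is taken to give the (2S)-flavanone in step 3; if the sense of induction is the opposite, the enantiomeric ligand is used and nothing else changes. Which enantiomer of Rh2(PTAD)4 (PTAD = (1-adamantyl)(N-phthalimido)acetate) gives the 3S cis ring in step 15, and which the 3R cis ring in step 21, is to be established on the first run.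

**Route**

Step 1
Reactants: 1 1-(2-hydroxy-3-methoxyphenyl)ethan-1-one
Product: 2 1-(5-chloro-2-hydroxy-3-methoxyphenyl)ethan-1-one
Conditions: NCS (1.05 equiv), p-TsOH·H2O (10 mol%), MeCN, rt
Reagents that add atoms: N-chlorosuccinimide, O=C1CCC(=O)N1Cl
Why: Electrophilic aromatic chlorination should go para to the free hydroxyl group (C5), the usual site of halogenation in 2-hydroxy-3-methoxyaryl carbonyl compounds, and installs the chloride used as coupling handle at the end.

Step 2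
Reactants: 2 1-(5-chloro-2-hydroxy-3-methoxyphenyl)ethan-1-one; 3 N,N-dimethylformamide dimethyl acetal
Product: 5 6-chloro-8-methoxy-4H-chromen-4-one, via enaminone 4 (not isolated)
Conditions: 3 (2 equiv), toluene, 100 °C; concentrate; conc. HCl, CH2Cl2, 40 °C
Reagents that add atoms: none
Why: Condensation of the methyl ketone with the amide acetal gives the enaminone, and acid then drives 6-endo addition of the phenol to the β-carbon with loss of dimethylamine (enaminone route to chromones), which closes the pyranone ring.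

Step 3
Reactants: 5 6-chloro-8-methoxy-4H-chromen-4-one; 6 (4-methoxyphenyl)boronic acid
Product: 7 (2S)-6-chloro-8-methoxy-2-(4-methoxyphenyl)-2,3-dihydro-4H-chromen-4-one
Conditions: Pd(OCOCF3)2 (5 mol%), (R)-t-BuPyOx (6 mol%), NH4PF6 (30 mol%), H2O (5 equiv), ClCH2CH2Cl, 60 °C
Reagents that add atoms: none
Why: Asymmetric conjugate addition of an arylboronic acid to a chromone under divalent palladium with a chiral pyridine-oxazoline: enantioface-selective insertion of the C2=C3 bond into the aryl–Pd bond, steered by the tert-butyl group of the ligand, sets C2 (S), and protonolysis of the palladium enolate by water releases the flavanone without passing through zerovalent palladium, so the aryl chloride is left alone.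

Step 4
Reactants: 7 (2S)-6-chloro-8-methoxy-2-(4-methoxyphenyl)-2,3-dihydro-4H-chromen-4-one
Product: 8 methyl (2S,3S)-5-chloro-7-methoxy-2-(4-methoxyphenyl)-2,3-dihydro-1-benzofuran-3-carboxylate
Conditions: PhI(OAc)2 (1.2 equiv), H2SO4, HC(OMe)3, rt
Reagents that add atoms: trimethyl orthoformate, COC(OC)OC
Why: Oxidative ring contraction of a flavanone with PhI(OAc)2 in acidic orthoformate: the enol ether is iodinated at C3, the benzo carbon C4a shifts from C4 to C3 as PhI leaves (1,2-aryl shift) and C4 ends as the methyl ester, while C2 is not involved and the new centre α to the ester forms trans to the C2 aryl group, which is also the arrangement favoured at equilibrium.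

Step 5
Reactants: 8 methyl (2S,3S)-5-chloro-7-methoxy-2-(4-methoxyphenyl)-2,3-dihydro-1-benzofuran-3-carboxylate; 9 dimethyl (1-diazo-2-oxopropyl)phosphonate
Product: 11 (2S,3S)-5-chloro-3-ethynyl-7-methoxy-2-(4-methoxyphenyl)-2,3-dihydro-1-benzofuran, via aldehyde 10 (not isolated)
Conditions: i-Bu2AlH (1.2 equiv), CH2Cl2, −78 °C; then MeOH, 9, K2CO3, −78 °C → rt
Reagents that add atoms: none
Why: Partial reduction stops at the aluminium hemiacetal at low temperature, methanol releases the aldehyde, and the Ohira–Bestmann reagent converts it in the same flask into the terminal alkyne (Seyferth–Gilbert homologation), with C3 expected to stay in the more stable trans arrangement even if it epimerises at the aldehyde stage.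

Step 6
Reactants: 11 (2S,3S)-5-chloro-3-ethynyl-7-methoxy-2-(4-methoxyphenyl)-2,3-dihydro-1-benzofuran; 12 trichloroacetyl chloride
Product: 13 4,4-dichloro-3-[(2S,3R)-5-chloro-7-methoxy-2-(4-methoxyphenyl)-2,3-dihydro-1-benzofuran-3-yl]cyclobut-2-en-1-one
Conditions: 12 (2 equiv, slow addition), Zn–Cu couple, Et2O/DME, rt
Reagents that add atoms: none
Why: Dichloroketene, generated from 12 by zinc, undergoes [2+2] cycloaddition with the terminal alkyne, its carbonyl carbon bonding to the terminal CH, to give the 3-substituted 4,4-dichlorocyclobutenone, while DME ties up the ZnCl2 formed.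

Step 7
Reactants: 13 4,4-dichloro-3-[(2S,3R)-5-chloro-7-methoxy-2-(4-methoxyphenyl)-2,3-dihydro-1-benzofuran-3-yl]cyclobut-2-en-1-one
Product: 14 3-[(2S,3S)-5-chloro-7-methoxy-2-(4-methoxyphenyl)-2,3-dihydro-1-benzofuran-3-yl]cyclobut-2-en-1-one
Conditions: Zn dust, AcOH, TMEDA, EtOH, 0 °C → rt
Reagents that add atoms: none
Why: Zinc removes both chlorines α to the carbonyl group (reductive dehalogenation of an α,α-dichloroketone) under buffered conditions that should spare the strained enone, the benzylic C3–H and the aryl chloride.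

Step 8
Reactants: 14 3-[(2S,3S)-5-chloro-7-methoxy-2-(4-methoxyphenyl)-2,3-dihydro-1-benzofuran-3-yl]cyclobut-2-en-1-one; 15 ethoxyethyne
Product: 20 3-[(2S,3S)-5-chloro-7-methoxy-2-(4-methoxyphenyl)-2,3-dihydro-1-benzofuran-3-yl]-5-ethoxyphenol, via vinylketene 16 (not isolated), via 2-vinylcyclobutenone 17 (not isolated), via dienylketene 18 (not isolated), via cyclohexadienone 19 (not isolated)
Conditions: 15 (3 equiv), toluene, 80 °C, sealed tube
Reagents that add atoms: none
Why: Thermal conrotatory 4π opening of 14 gives vinylketene 16, whose electrophilic carbonyl carbon bonds to the nucleophilic CH terminus of 15 in a regiospecific [2+2] cycloaddition to give 17; a second 4π opening gives dienylketene 18, which closes the six-membered carbocycle by disrotatory 6π electrocyclisation (ketene carbon to terminal methylene) to dienone 19 and tautomerises to phenol 20. The closest known reaction type is the Danheiser benzannulation of a cyclobutenone with an alkynyl ether, which delivers resorcinol monoethers. The two new ring bonds are C(OH)–CH (to the CH between the oxygens) and C(OEt)–CH (to the CH between the ethoxy group and the C3 substituent), so hydroxyl and ethoxy end meta to each other with hydrogen between them and the dihydrobenzofuran carbon meta to both. No stereocentre is created: the sp3 ring carbon of 17 is a transient, unselective centre erased on ring opening. The step needs regioselectivity, which the polarity of ketene and ynol ether secures, and configurational integrity at C3 of the dihydrobenzofuran, which the absence of acid, base and metal secures, together with the unsubstituted methylene terminus of 16, which leaves no 1,5-hydrogen shift that could involve the C3–H.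

Step 9
Reactants: 20 3-[(2S,3S)-5-chloro-7-methoxy-2-(4-methoxyphenyl)-2,3-dihydro-1-benzofuran-3-yl]-5-ethoxyphenol
Product: 21 (2S,3S)-5-chloro-3-(3-ethoxy-5-methoxyphenyl)-7-methoxy-2-(4-methoxyphenyl)-2,3-dihydro-1-benzofuran
Conditions: MeI, K2CO3, acetone, 50 °C
Reagents that add atoms: iodomethane, CI
Why: Williamson etherification of the phenoxide removes the acidic OH before the palladium coupling and leaves every oxygen as an alkyl ether that BBr3 cleaves in the last step.

Step 10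
Reactants: 22 2-bromo-4,6-dimethoxybenzaldehyde
Product: 23 2-bromo-6-hydroxy-4-methoxybenzaldehyde
Conditions: BCl3 (1.1 equiv), CH2Cl2, −78 → 0 °C; H2O
Reagents that add atoms: none
Why: Chelation-directed Lewis-acid ether cleavage: BCl3 bound to the formyl oxygen delivers chloride only to the ortho methoxy group, so the para methoxy group should survive.

Step 11
Reactants: 23 2-bromo-6-hydroxy-4-methoxybenzaldehyde; 24 1-(chloromethyl)-4-methoxybenzene
Product: 25 2-bromo-4-methoxy-6-[(4-methoxyphenyl)methoxy]benzaldehyde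
Conditions: K2CO3, Bu4NI (cat.), DMF, 60 °C
Reagents that add atoms: none
Why: Williamson O-benzylation, in which the 4-methoxybenzyl group is not a protecting group but supplies C2 of unit 3 together with its aryl substituent.

Step 12
Reactants: 25 2-bromo-4-methoxy-6-[(4-methoxyphenyl)methoxy]benzaldehyde; 26 (3,5-dimethoxyphenyl)magnesium bromide
Product: 27 {2-bromo-4-methoxy-6-[(4-methoxyphenyl)methoxy]phenyl}(3,5-dimethoxyphenyl)methanol
Conditions: THF, 0 °C → rt; aq. NH4Cl
Reagents that add atoms: none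
Why: Grignard 1,2-addition to the aldehyde forms the bond between ring C and the future C3 of unit 3, and the racemic carbinol centre is removed in the next step.

Step 13
Reactants: 27 {2-bromo-4-methoxy-6-[(4-methoxyphenyl)methoxy]phenyl}(3,5-dimethoxyphenyl)methanol
Product: 28 {2-bromo-4-methoxy-6-[(4-methoxyphenyl)methoxy]phenyl}(3,5-dimethoxyphenyl)methanone
Conditions: Dess–Martin periodinane, CH2Cl2, rt
Reagents that add atoms: none
Why: Dess–Martin oxidation of the diaryl carbinol gives the ketone under near-neutral conditions that leave the benzyl ether and the aryl bromide untouched.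

Step 14
Reactants: 28 {2-bromo-4-methoxy-6-[(4-methoxyphenyl)methoxy]phenyl}(3,5-dimethoxyphenyl)methanone
Product: 29 [{2-bromo-4-methoxy-6-[(4-methoxyphenyl)methoxy]phenyl}(3,5-dimethoxyphenyl)methylidene]hydrazine
Conditions: N2H4·H2O (20 equiv), AcOH (cat.), n-BuOH, 110 °C
Reagents that add atoms: hydrazine (as hydrate), NN
Why: Acid-catalysed condensation of the ketone with hydrazine gives the N-unsubstituted hydrazone, with excess reagent and heat chosen because the carbonyl group carries a di-ortho-substituted ring.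

Step 15
Reactants: 29 [{2-bromo-4-methoxy-6-[(4-methoxyphenyl)methoxy]phenyl}(3,5-dimethoxyphenyl)methylidene]hydrazine
Product: 31 (2R,3S)-4-bromo-3-(3,5-dimethoxyphenyl)-6-methoxy-2-(4-methoxyphenyl)-2,3-dihydro-1-benzofuran, via diaryldiazomethane 30 (not isolated)
Conditions: MnO2 (8 equiv), CH2Cl2, 0 °C; then Rh2(PTAD)4 (1 mol%, enantiomer chosen for the 3S cis ring), 0 °C → rt
Reagents that add atoms: none
Why: MnO2 dehydrogenates the hydrazone to the diaryldiazomethane, and the chiral dirhodium tetracarboxylate converts it into a donor/donor carbene that inserts into a benzylic C–H bond of the OCH2 group (intramolecular 1,5 C–H insertion closing the five-membered ring), the concerted insertion giving the cis ring and the catalyst selecting carbene face and enantiotopic hydrogen so that C3 is S and C2 is R.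

Step 16
Reactants: 31 (2R,3S)-4-bromo-3-(3,5-dimethoxyphenyl)-6-methoxy-2-(4-methoxyphenyl)-2,3-dihydro-1-benzofuran
Product: 32 (2S,3S)-4-bromo-3-(3,5-dimethoxyphenyl)-6-methoxy-2-(4-methoxyphenyl)-2,3-dihydro-1-benzofuran
Conditions: CF3CO2H (5 equiv), CH2Cl2 (dilute), 0 °C → rt
Reagents that add atoms: none
Why: Acid-mediated epimerisation of a 2-aryl-2,3-dihydrobenzofuran: reversible ionisation of the C2–O bond to the 4-methoxybenzyl cation and re-closure by the phenol lead to the more stable trans isomer, so C2 becomes S under thermodynamic control while C3 keeps the configuration set by the catalyst.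

Step 17
Reactants: 33 4-bromo-2-hydroxybenzaldehyde; 24 1-(chloromethyl)-4-methoxybenzene
Product: 34 4-bromo-2-[(4-methoxyphenyl)methoxy]benzaldehyde
Conditions: K2CO3, Bu4NI (cat.), DMF, 60 °C
Reagents that add atoms: none
Why: Williamson O-benzylation, where this benzyl group later becomes C2 of unit 2 with its 4-methoxyphenyl group.

Step 18
Reactants: 32 (2S,3S)-4-bromo-3-(3,5-dimethoxyphenyl)-6-methoxy-2-(4-methoxyphenyl)-2,3-dihydro-1-benzofuran; 34 4-bromo-2-[(4-methoxyphenyl)methoxy]benzaldehyde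
Product: 36 {4-bromo-2-[(4-methoxyphenyl)methoxy]phenyl}[(2S,3S)-3-(3,5-dimethoxyphenyl)-6-methoxy-2-(4-methoxyphenyl)-2,3-dihydro-1-benzofuran-4-yl]methanol, via aryllithium 35 (not isolated)
Conditions: n-BuLi (1.05 equiv), THF, −78 °C; then 34, −78 → 0 °C; aq. NH4Cl
Reagents that add atoms: none
Why: Bromine–lithium exchange at C4 of unit 3 is faster than any deprotonation, and the aryllithium adds to the aldehyde of 34 faster than it exchanges with the second aryl bromide (1,2-addition), which forms the bond between ring C and the future C3 of unit 2 and gives carbinol epimers that converge in the next step.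

Step 19
Reactants: 36 {4-bromo-2-[(4-methoxyphenyl)methoxy]phenyl}[(2S,3S)-3-(3,5-dimethoxyphenyl)-6-methoxy-2-(4-methoxyphenyl)-2,3-dihydro-1-benzofuran-4-yl]methanol
Product: 37 {4-bromo-2-[(4-methoxyphenyl)methoxy]phenyl}[(2S,3S)-3-(3,5-dimethoxyphenyl)-6-methoxy-2-(4-methoxyphenyl)-2,3-dihydro-1-benzofuran-4-yl]methanone
Conditions: Dess–Martin periodinane, CH2Cl2, rt
Reagents that add atoms: none
Why: Dess–Martin oxidation of the diaryl carbinol to the ketone removes the carbinol stereocentre and does not touch the dihydrobenzofuran.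

Step 20
Reactants: 37 {4-bromo-2-[(4-methoxyphenyl)methoxy]phenyl}[(2S,3S)-3-(3,5-dimethoxyphenyl)-6-methoxy-2-(4-methoxyphenyl)-2,3-dihydro-1-benzofuran-4-yl]methanone
Product: 38 [{4-bromo-2-[(4-methoxyphenyl)methoxy]phenyl}[(2S,3S)-3-(3,5-dimethoxyphenyl)-6-methoxy-2-(4-methoxyphenyl)-2,3-dihydro-1-benzofuran-4-yl]methylidene]hydrazine
Conditions: N2H4·H2O (20 equiv), AcOH (cat.), n-BuOH, 110 °C
Reagents that add atoms: hydrazine (as hydrate), NN
Why: Acid-catalysed condensation with hydrazine as in step 14, here on a ketone whose two rings each carry only one ortho substituent.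

Step 21
Reactants: 38 [{4-bromo-2-[(4-methoxyphenyl)methoxy]phenyl}[(2S,3S)-3-(3,5-dimethoxyphenyl)-6-methoxy-2-(4-methoxyphenyl)-2,3-dihydro-1-benzofuran-4-yl]methylidene]hydrazine
Product: 40 (2S,3R)-6-bromo-3-[(2S,3S)-3-(3,5-dimethoxyphenyl)-6-methoxy-2-(4-methoxyphenyl)-2,3-dihydro-1-benzofuran-4-yl]-2-(4-methoxyphenyl)-2,3-dihydro-1-benzofuran, via diaryldiazomethane 39 (not isolated)
Conditions: MnO2 (8 equiv), CH2Cl2, 0 °C; then Rh2(PTAD)4 (1 mol%, enantiomer chosen for the 3R cis ring), 0 °C → rt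
Reagents that add atoms: none
Why: The same hydrazone oxidation and rhodium carbene 1,5 C–H insertion as in step 15, now with the enantiomeric catalyst, which should override the bias of the remote centres of unit 3 and set C3 of unit 2 as R and C2 as S in the cis ring.

Step 22
Reactants: 40 (2S,3R)-6-bromo-3-[(2S,3S)-3-(3,5-dimethoxyphenyl)-6-methoxy-2-(4-methoxyphenyl)-2,3-dihydro-1-benzofuran-4-yl]-2-(4-methoxyphenyl)-2,3-dihydro-1-benzofuran
Product: 41 (2R,3R)-6-bromo-3-[(2S,3S)-3-(3,5-dimethoxyphenyl)-6-methoxy-2-(4-methoxyphenyl)-2,3-dihydro-1-benzofuran-4-yl]-2-(4-methoxyphenyl)-2,3-dihydro-1-benzofuran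
Conditions: CF3CO2H (5 equiv), CH2Cl2 (dilute), 0 °C → rt
Reagents that add atoms: none
Why: Acid epimerisation at C2 of unit 2 through the benzylic cation as in step 16 gives the trans (2R,3R) ring, while unit 3, already trans, can only ionise and re-close to itself.

Step 23
Reactants: 41 (2R,3R)-6-bromo-3-[(2S,3S)-3-(3,5-dimethoxyphenyl)-6-methoxy-2-(4-methoxyphenyl)-2,3-dihydro-1-benzofuran-4-yl]-2-(4-methoxyphenyl)-2,3-dihydro-1-benzofuran; 42 4,4,5,5-tetramethyl-2-vinyl-1,3,2-dioxaborolane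
Product: 43 2-[(E)-2-{(2R,3R)-3-[(2S,3S)-3-(3,5-dimethoxyphenyl)-6-methoxy-2-(4-methoxyphenyl)-2,3-dihydro-1-benzofuran-4-yl]-2-(4-methoxyphenyl)-2,3-dihydro-1-benzofuran-6-yl}ethenyl]-4,4,5,5-tetramethyl-1,3,2-dioxaborolane
Conditions: 42 (1.5 equiv), Pd(P(t-Bu)3)2 (5 mol%), i-Pr2NH, toluene, 80 °C
Reagents that add atoms: none
Why: Mizoroki–Heck reaction of the aryl bromide with the vinylboronate: with an amine base and no water or hydroxide, transmetalation from boron is slow, so the aryl–Pd species adds to the terminal carbon of the vinyl group and syn β-hydride elimination gives the (E)-alkenylboronate.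

Step 24
Reactants: 21 (2S,3S)-5-chloro-3-(3-ethoxy-5-methoxyphenyl)-7-methoxy-2-(4-methoxyphenyl)-2,3-dihydro-1-benzofuran; 43 2-[(E)-2-{(2R,3R)-3-[(2S,3S)-3-(3,5-dimethoxyphenyl)-6-methoxy-2-(4-methoxyphenyl)-2,3-dihydro-1-benzofuran-4-yl]-2-(4-methoxyphenyl)-2,3-dihydro-1-benzofuran-6-yl}ethenyl]-4,4,5,5-tetramethyl-1,3,2-dioxaborolane
Product: 44 (2S,3S)-5-[(E)-2-{(2R,3R)-3-[(2S,3S)-3-(3,5-dimethoxyphenyl)-6-methoxy-2-(4-methoxyphenyl)-2,3-dihydro-1-benzofuran-4-yl]-2-(4-methoxyphenyl)-2,3-dihydro-1-benzofuran-6-yl}ethenyl]-3-(3-ethoxy-5-methoxyphenyl)-7-methoxy-2-(4-methoxyphenyl)-2,3-dihydro-1-benzofuran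
Conditions: Pd(OAc)2 (5 mol%), SPhos (10 mol%), K3PO4, toluene/H2O (10:1), 90 °C
Reagents that add atoms: none
Why: Suzuki–Miyaura coupling in which the electron-rich dialkylbiarylphosphine lets zerovalent palladium insert into the aryl chloride, and transmetalation and reductive elimination proceed with retention of the E alkene geometry.

Step 25
Reactants: 44 (2S,3S)-5-[(E)-2-{(2R,3R)-3-[(2S,3S)-3-(3,5-dimethoxyphenyl)-6-methoxy-2-(4-methoxyphenyl)-2,3-dihydro-1-benzofuran-4-yl]-2-(4-methoxyphenyl)-2,3-dihydro-1-benzofuran-6-yl}ethenyl]-3-(3-ethoxy-5-methoxyphenyl)-7-methoxy-2-(4-methoxyphenyl)-2,3-dihydro-1-benzofuran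
Product: 45 (2S,3S)-3-(3,5-dihydroxyphenyl)-5-[(E)-2-{(2R,3R)-3-[(2S,3S)-3-(3,5-dihydroxyphenyl)-6-hydroxy-2-(4-hydroxyphenyl)-2,3-dihydro-1-benzofuran-4-yl]-2-(4-hydroxyphenyl)-2,3-dihydro-1-benzofuran-6-yl}ethenyl]-2-(4-hydroxyphenyl)-2,3-dihydro-1-benzofuran-7-ol
Conditions: BBr3 (30 equiv), CH2Cl2, −78 °C → rt; then H2O
Reagents that add atoms: none
Why: Lewis-acid dealkylation of aryl alkyl ethers with BBr3 should free all nine phenols (eight methyl ethers, one ethyl ether), and because the three trans rings are the thermodynamic isomers any reversible C2–O ionisation should return the same configuration.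

**Compound list**

1 | 1-(2-hydroxy-3-methoxyphenyl)ethan-1-one | CC(=O)c1cccc(OC)c1O | starting material
2 | 1-(5-chloro-2-hydroxy-3-methoxyphenyl)ethan-1-one | CC(=O)c1cc(Cl)cc(OC)c1O | intermediate
3 | N,N-dimethylformamide dimethyl acetal | COC(OC)N(C)C | starting material
4 | (E)-1-(5-chloro-2-hydroxy-3-methoxyphenyl)-3-(dimethylamino)prop-2-en-1-one | CN(C)/C=C/C(=O)c1cc(Cl)cc(OC)c1O | intermediate
5 | 6-chloro-8-methoxy-4H-chromen-4-one | COc1cc(Cl)cc2c(=O)ccoc12 | intermediate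
6 | (4-methoxyphenyl)boronic acid | COc1ccc(B(O)O)cc1 | starting material
7 | (2S)-6-chloro-8-methoxy-2-(4-methoxyphenyl)-2,3-dihydro-4H-chromen-4-one | COc1ccc([C@@H]2CC(=O)c3cc(Cl)cc(OC)c3O2)cc1 | intermediate
8 | methyl (2S,3S)-5-chloro-7-methoxy-2-(4-methoxyphenyl)-2,3-dihydro-1-benzofuran-3-carboxylate (trans) | COc1ccc([C@H]2Oc3c(OC)cc(Cl)cc3[C@@H]2C(=O)OC)cc1 | intermediate
9 | dimethyl (1-diazo-2-oxopropyl)phosphonate | COP(=O)(OC)C(=[N+]=[N-])C(C)=O | starting material
10 | (2S,3S)-5-chloro-7-methoxy-2-(4-methoxyphenyl)-2,3-dihydro-1-benzofuran-3-carbaldehyde | COc1ccc([C@H]2Oc3c(OC)cc(Cl)cc3[C@@H]2C=O)cc1 | intermediate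
11 | (2S,3S)-5-chloro-3-ethynyl-7-methoxy-2-(4-methoxyphenyl)-2,3-dihydro-1-benzofuran | COc1ccc([C@H]2Oc3c(OC)cc(Cl)cc3[C@@H]2C#C)cc1 | intermediate
12 | trichloroacetyl chloride | O=C(Cl)C(Cl)(Cl)Cl | starting material
13 | 4,4-dichloro-3-[(2S,3R)-5-chloro-7-methoxy-2-(4-methoxyphenyl)-2,3-dihydro-1-benzofuran-3-yl]cyclobut-2-en-1-one (same trans geometry; the C3 descriptor changes through ligand priority only) | COc1ccc([C@H]2Oc3c(OC)cc(Cl)cc3[C@@H]2C2=CC(=O)C2(Cl)Cl)cc1 | intermediate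
14 | 3-[(2S,3S)-5-chloro-7-methoxy-2-(4-methoxyphenyl)-2,3-dihydro-1-benzofuran-3-yl]cyclobut-2-en-1-one | COc1ccc([C@H]2Oc3c(OC)cc(Cl)cc3[C@@H]2C2=CC(=O)C2)cc1 | intermediate
15 | ethoxyethyne (ethoxyacetylene) | CCOC#C | starting material
16 | 3-[(2S,3S)-5-chloro-7-methoxy-2-(4-methoxyphenyl)-2,3-dihydro-1-benzofuran-3-yl]buta-1,3-dien-1-one | COc1ccc([C@H]2Oc3c(OC)cc(Cl)cc3[C@@H]2C(=C)C=C=O)cc1 | intermediate
17 | 3-ethoxy-4-{1-[(2S,3S)-5-chloro-7-methoxy-2-(4-methoxyphenyl)-2,3-dihydro-1-benzofuran-3-yl]ethenyl}cyclobut-2-en-1-one (both epimers at C4 of the four-membered ring) | COc1ccc([C@H]2Oc3c(OC)cc(Cl)cc3[C@@H]2C(=C)C2C(=O)C=C2OCC)cc1 | intermediate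
18 | (3E)-3-ethoxy-5-[(2S,3S)-5-chloro-7-methoxy-2-(4-methoxyphenyl)-2,3-dihydro-1-benzofuran-3-yl]hexa-1,3,5-trien-1-one | COc1ccc([C@H]2Oc3c(OC)cc(Cl)cc3[C@@H]2C(=C)/C=C(/OCC)C=C=O)cc1 | intermediate
19 | 3-ethoxy-5-[(2S,3S)-5-chloro-7-methoxy-2-(4-methoxyphenyl)-2,3-dihydro-1-benzofuran-3-yl]cyclohexa-2,4-dien-1-one | COc1ccc([C@H]2Oc3c(OC)cc(Cl)cc3[C@@H]2C2=CC(OCC)=CC(=O)C2)cc1 | intermediate
20 | 3-[(2S,3S)-5-chloro-7-methoxy-2-(4-methoxyphenyl)-2,3-dihydro-1-benzofuran-3-yl]-5-ethoxyphenol | COc1ccc([C@H]2Oc3c(OC)cc(Cl)cc3[C@@H]2c2cc(O)cc(OCC)c2)cc1 | intermediate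
21 | (2S,3S)-5-chloro-3-(3-ethoxy-5-methoxyphenyl)-7-methoxy-2-(4-methoxyphenyl)-2,3-dihydro-1-benzofuran | COc1ccc([C@H]2Oc3c(OC)cc(Cl)cc3[C@@H]2c2cc(OC)cc(OCC)c2)cc1 | intermediate
22 | 2-bromo-4,6-dimethoxybenzaldehyde | COc1cc(Br)c(C=O)c(OC)c1 | starting material
23 | 2-bromo-6-hydroxy-4-methoxybenzaldehyde | COc1cc(O)c(C=O)c(Br)c1 | intermediate
24 | 1-(chloromethyl)-4-methoxybenzene | COc1ccc(CCl)cc1 | starting material
25 | 2-bromo-4-methoxy-6-[(4-methoxyphenyl)methoxy]benzaldehyde | COc1ccc(COc2cc(OC)cc(Br)c2C=O)cc1 | intermediate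
26 | (3,5-dimethoxyphenyl)magnesium bromide (THF solution) | COc1cc(OC)cc([Mg]Br)c1 | starting material
27 | {2-bromo-4-methoxy-6-[(4-methoxyphenyl)methoxy]phenyl}(3,5-dimethoxyphenyl)methanol (racemic) | COc1ccc(COc2cc(OC)cc(Br)c2C(O)c2cc(OC)cc(OC)c2)cc1 | intermediate
28 | {2-bromo-4-methoxy-6-[(4-methoxyphenyl)methoxy]phenyl}(3,5-dimethoxyphenyl)methanone | COc1ccc(COc2cc(OC)cc(Br)c2C(=O)c2cc(OC)cc(OC)c2)cc1 | intermediate
29 | [{2-bromo-4-methoxy-6-[(4-methoxyphenyl)methoxy]phenyl}(3,5-dimethoxyphenyl)methylidene]hydrazine (E/Z mixture) | COc1ccc(COc2cc(OC)cc(Br)c2C(=NN)c2cc(OC)cc(OC)c2)cc1 | intermediate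
30 | 1-bromo-2-[diazo(3,5-dimethoxyphenyl)methyl]-5-methoxy-3-[(4-methoxyphenyl)methoxy]benzene | COc1ccc(COc2cc(OC)cc(Br)c2C(=[N+]=[N-])c2cc(OC)cc(OC)c2)cc1 | intermediate
31 | (2R,3S)-4-bromo-3-(3,5-dimethoxyphenyl)-6-methoxy-2-(4-methoxyphenyl)-2,3-dihydro-1-benzofuran (cis) | Brc1cc(OC)cc2c1[C@H](c1cc(OC)cc(OC)c1)[C@H](c1ccc(OC)cc1)O2 | intermediate
32 | (2S,3S)-4-bromo-3-(3,5-dimethoxyphenyl)-6-methoxy-2-(4-methoxyphenyl)-2,3-dihydro-1-benzofuran (trans) | Brc1cc(OC)cc2c1[C@H](c1cc(OC)cc(OC)c1)[C@@H](c1ccc(OC)cc1)O2 | intermediate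
33 | 4-bromo-2-hydroxybenzaldehyde | O=Cc1ccc(Br)cc1O | starting material
34 | 4-bromo-2-[(4-methoxyphenyl)methoxy]benzaldehyde | COc1ccc(COc2cc(Br)ccc2C=O)cc1 | intermediate
35 | [(2S,3S)-3-(3,5-dimethoxyphenyl)-6-methoxy-2-(4-methoxyphenyl)-2,3-dihydro-1-benzofuran-4-yl]lithium | [Li]c1cc(OC)cc2c1[C@H](c1cc(OC)cc(OC)c1)[C@@H](c1ccc(OC)cc1)O2 | intermediate
36 | {4-bromo-2-[(4-methoxyphenyl)methoxy]phenyl}[(2S,3S)-3-(3,5-dimethoxyphenyl)-6-methoxy-2-(4-methoxyphenyl)-2,3-dihydro-1-benzofuran-4-yl]methanol (both carbinol epimers) | OC(c1ccc(Br)cc1OCc1ccc(OC)cc1)c1cc(OC)cc2c1[C@H](c1cc(OC)cc(OC)c1)[C@@H](c1ccc(OC)cc1)O2 | intermediate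
37 | {4-bromo-2-[(4-methoxyphenyl)methoxy]phenyl}[(2S,3S)-3-(3,5-dimethoxyphenyl)-6-methoxy-2-(4-methoxyphenyl)-2,3-dihydro-1-benzofuran-4-yl]methanone | O=C(c1ccc(Br)cc1OCc1ccc(OC)cc1)c1cc(OC)cc2c1[C@H](c1cc(OC)cc(OC)c1)[C@@H](c1ccc(OC)cc1)O2 | intermediate
38 | [{4-bromo-2-[(4-methoxyphenyl)methoxy]phenyl}[(2S,3S)-3-(3,5-dimethoxyphenyl)-6-methoxy-2-(4-methoxyphenyl)-2,3-dihydro-1-benzofuran-4-yl]methylidene]hydrazine (E/Z mixture) | NN=C(c1ccc(Br)cc1OCc1ccc(OC)cc1)c1cc(OC)cc2c1[C@H](c1cc(OC)cc(OC)c1)[C@@H](c1ccc(OC)cc1)O2 | intermediate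
39 | (2S,3S)-4-[{4-bromo-2-[(4-methoxyphenyl)methoxy]phenyl}(diazo)methyl]-3-(3,5-dimethoxyphenyl)-6-methoxy-2-(4-methoxyphenyl)-2,3-dihydro-1-benzofuran | [N-]=[N+]=C(c1ccc(Br)cc1OCc1ccc(OC)cc1)c1cc(OC)cc2c1[C@H](c1cc(OC)cc(OC)c1)[C@@H](c1ccc(OC)cc1)O2 | intermediate
40 | (2S,3R)-6-bromo-3-[(2S,3S)-3-(3,5-dimethoxyphenyl)-6-methoxy-2-(4-methoxyphenyl)-2,3-dihydro-1-benzofuran-4-yl]-2-(4-methoxyphenyl)-2,3-dihydro-1-benzofuran (new ring cis) | Brc1ccc2c(c1)O[C@H](c1ccc(OC)cc1)[C@@H]2c1cc(OC)cc2c1[C@H](c1cc(OC)cc(OC)c1)[C@@H](c1ccc(OC)cc1)O2 | intermediate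
41 | (2R,3R)-6-bromo-3-[(2S,3S)-3-(3,5-dimethoxyphenyl)-6-methoxy-2-(4-methoxyphenyl)-2,3-dihydro-1-benzofuran-4-yl]-2-(4-methoxyphenyl)-2,3-dihydro-1-benzofuran (both rings trans) | Brc1ccc2c(c1)O[C@@H](c1ccc(OC)cc1)[C@@H]2c1cc(OC)cc2c1[C@H](c1cc(OC)cc(OC)c1)[C@@H](c1ccc(OC)cc1)O2 | intermediate
42 | 4,4,5,5-tetramethyl-2-vinyl-1,3,2-dioxaborolane | C=CB1OC(C)(C)C(C)(C)O1 | starting material
43 | 2-[(E)-2-{(2R,3R)-3-[(2S,3S)-3-(3,5-dimethoxyphenyl)-6-methoxy-2-(4-methoxyphenyl)-2,3-dihydro-1-benzofuran-4-yl]-2-(4-methoxyphenyl)-2,3-dihydro-1-benzofuran-6-yl}ethenyl]-4,4,5,5-tetramethyl-1,3,2-dioxaborolane | CC1(C)OB(/C=C/c2ccc3c(c2)O[C@@H](c2ccc(OC)cc2)[C@@H]3c2cc(OC)cc3c2[C@H](c2cc(OC)cc(OC)c2)[C@@H](c2ccc(OC)cc2)O3)OC1(C)C | intermediate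
44 | (2S,3S)-5-[(E)-2-{(2R,3R)-3-[(2S,3S)-3-(3,5-dimethoxyphenyl)-6-methoxy-2-(4-methoxyphenyl)-2,3-dihydro-1-benzofuran-4-yl]-2-(4-methoxyphenyl)-2,3-dihydro-1-benzofuran-6-yl}ethenyl]-3-(3-ethoxy-5-methoxyphenyl)-7-methoxy-2-(4-methoxyphenyl)-2,3-dihydro-1-benzofuran | COc1ccc([C@H]2Oc3c(OC)cc(/C=C/c4ccc5c(c4)O[C@@H](c4ccc(OC)cc4)[C@@H]5c4cc(OC)cc5c4[C@H](c4cc(OC)cc(OC)c4)[C@@H](c4ccc(OC)cc4)O5)cc3[C@@H]2c2cc(OC)cc(OCC)c2)cc1 | intermediate
45 | CNP0265934.1, (2S,3S)-3-(3,5-dihydroxyphenyl)-5-[(E)-2-{(2R,3R)-3-[(2S,3S)-3-(3,5-dihydroxyphenyl)-6-hydroxy-2-(4-hydroxyphenyl)-2,3-dihydro-1-benzofuran-4-yl]-2-(4-hydroxyphenyl)-2,3-dihydro-1-benzofuran-6-yl}ethenyl]-2-(4-hydroxyphenyl)-2,3-dihydro-1-benzofuran-7-ol | Oc1ccc([C@H]2Oc3c(O)cc(/C=C/c4ccc5c(c4)O[C@@H](c4ccc(O)cc4)[C@@H]5c4cc(O)cc5c4[C@H](c4cc(O)cc(O)c4)[C@@H](c4ccc(O)cc4)O5)cc3[C@@H]2c2cc(O)cc(O)c2)cc1 | target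

**Step count and risks**

Total: 25 steps. Longest linear sequence: 15 steps (22 to 45 through steps 10–16 and 18–25). The west branch (steps 1–9) joins at step 24, and step 17 is a one-step side branch.

Steps most likely to fail:

Step 14. The condensation may stall because the carbonyl carbon is shielded on both faces by the bromine and the benzyloxy group of the twisted ring, and on prolonged heating the hydrazone nitrogen may displace the ortho bromide. The fallback sets out from aldehyde 25 and makes the C=N bond by addition instead of condensation. I2 and aqueous NH3 in THF convert 25 into 2-bromo-4-methoxy-6-[(4-methoxyphenyl)methoxy]benzonitrile F1. Grignard reagent 26 then adds to the linear, unshielded nitrile carbon (THF, 60 °C, methanol quench) to give the N–H ketimine {2-bromo-4-methoxy-6-[(4-methoxyphenyl)methoxy]phenyl}(3,5-dimethoxyphenyl)methanimine F2. Exchange of NH for NNH2 with N2H4·H2O and AcOH in EtOH (transimination, which needs no dehydration at the crowded carbon) comes back to the route at hydrazone 29.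

Step 8. Ethoxyacetylene may fragment thermally before it traps the vinylketene, the vinylketene may dimerise or acylate the product phenol, and the C3–H may be lost through enolisation of the cyclobutenone at 80 °C. The fallback sets out from ester 8 and makes the C3–aryl bond directly. LiOH in THF/H2O gives (2S,3S)-5-chloro-7-methoxy-2-(4-methoxyphenyl)-2,3-dihydro-1-benzofuran-3-carboxylic acid F3. N-Hydroxyphthalimide and diisopropylcarbodiimide give its 1,3-dioxoisoindolin-2-yl ester F4. (3,5-Dimethoxyphenyl)zinc chloride F5, made from 26 and ZnCl2, is coupled with F4 under NiCl2(dme) and 4,4'-di-tert-butyl-2,2'-bipyridine in THF/DMF (decarboxylative arylation through the C3 radical, which should be captured anti to the C2 aryl group). This gives (2S,3S)-5-chloro-3-(3,5-dimethoxyphenyl)-7-methoxy-2-(4-methoxyphenyl)-2,3-dihydro-1-benzofuran F6. F6 takes the place of 21 in step 24 and gives the nonamethyl ether of the target F7, and the conditions of step 25 then come back to the route at 45.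

Step 25. BBr3 may ionise the three benzylic C2–O bonds while the stilbene is present, so that the cations add to the double bond or to neighbouring arenes; HBr may add to the alkene; and cleavage of nine ethers may stay incomplete. The fallback sets out from 21 and 41, dealkylates before the stilbene exists and ends with silyl ethers. BBr3 converts 21 into 5-[(2S,3S)-5-chloro-7-hydroxy-2-(4-hydroxyphenyl)-2,3-dihydro-1-benzofuran-3-yl]benzene-1,3-diol F8, and TBSCl with imidazole in DMF gives its tetrakis(tert-butyldimethylsilyl) ether F9. In the same way 41 gives the pentaphenol bromide of units 2 and 3 F10 and its pentakis(tert-butyldimethylsilyl) ether F11. A Mizoroki–Heck reaction of F11 with 42 as in step 23 gives the silylated (E)-alkenylboronate F12. Suzuki–Miyaura coupling of F9 with F12 as in step 24 gives the nonakis(tert-butyldimethylsilyl) ether of the target F13; partial loss of silyl groups there would be harmless. Bu4NF buffered with AcOH in THF removes all silyl groups without acid and comes back to the route at 45.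

**Further compounds**

F1 | step 14 | 2-bromo-4-methoxy-6-[(4-methoxyphenyl)methoxy]benzonitrile | COc1ccc(COc2cc(OC)cc(Br)c2C#N)cc1
F2 | step 14 | {2-bromo-4-methoxy-6-[(4-methoxyphenyl)methoxy]phenyl}(3,5-dimethoxyphenyl)methanimine | COc1ccc(COc2cc(OC)cc(Br)c2C(=N)c2cc(OC)cc(OC)c2)cc1
F3 | step 8 | (2S,3S)-5-chloro-7-methoxy-2-(4-methoxyphenyl)-2,3-dihydro-1-benzofuran-3-carboxylic acid | COc1ccc([C@H]2Oc3c(OC)cc(Cl)cc3[C@@H]2C(=O)O)cc1
F4 | step 8 | 1,3-dioxoisoindolin-2-yl (2S,3S)-5-chloro-7-methoxy-2-(4-methoxyphenyl)-2,3-dihydro-1-benzofuran-3-carboxylate | COc1ccc([C@H]2Oc3c(OC)cc(Cl)cc3[C@@H]2C(=O)ON2C(=O)c3ccccc3C2=O)cc1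
F5 | step 8 | (3,5-dimethoxyphenyl)zinc chloride | COc1cc(OC)cc([Zn]Cl)c1
F6 | step 8 | (2S,3S)-5-chloro-3-(3,5-dimethoxyphenyl)-7-methoxy-2-(4-methoxyphenyl)-2,3-dihydro-1-benzofuran | COc1ccc([C@H]2Oc3c(OC)cc(Cl)cc3[C@@H]2c2cc(OC)cc(OC)c2)cc1
F7 | step 8 | nonamethyl ether of the target (as 44 with OMe in place of OEt) | COc1ccc([C@H]2Oc3c(OC)cc(/C=C/c4ccc5c(c4)O[C@@H](c4ccc(OC)cc4)[C@@H]5c4cc(OC)cc5c4[C@H](c4cc(OC)cc(OC)c4)[C@@H](c4ccc(OC)cc4)O5)cc3[C@@H]2c2cc(OC)cc(OC)c2)cc1
F8 | step 25 | 5-[(2S,3S)-5-chloro-7-hydroxy-2-(4-hydroxyphenyl)-2,3-dihydro-1-benzofuran-3-yl]benzene-1,3-diol | Oc1ccc([C@H]2Oc3c(O)cc(Cl)cc3[C@@H]2c2cc(O)cc(O)c2)cc1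
F9 | step 25 | tetrakis(tert-butyldimethylsilyl) ether of F8 | CC(C)(C)[Si](C)(C)Oc1ccc([C@H]2Oc3c(O[Si](C)(C)C(C)(C)C)cc(Cl)cc3[C@@H]2c2cc(O[Si](C)(C)C(C)(C)C)cc(O[Si](C)(C)C(C)(C)C)c2)cc1
F10 | step 25 | 5-[(2S,3S)-4-[(2R,3R)-6-bromo-2-(4-hydroxyphenyl)-2,3-dihydro-1-benzofuran-3-yl]-6-hydroxy-2-(4-hydroxyphenyl)-2,3-dihydro-1-benzofuran-3-yl]benzene-1,3-diol | Brc1ccc2c(c1)O[C@@H](c1ccc(O)cc1)[C@@H]2c1cc(O)cc2c1[C@H](c1cc(O)cc(O)c1)[C@@H](c1ccc(O)cc1)O2
F11 | step 25 | pentakis(tert-butyldimethylsilyl) ether of F10 | Brc1ccc2c(c1)O[C@@H](c1ccc(O[Si](C)(C)C(C)(C)C)cc1)[C@@H]2c1cc(O[Si](C)(C)C(C)(C)C)cc2c1[C@H](c1cc(O[Si](C)(C)C(C)(C)C)cc(O[Si](C)(C)C(C)(C)C)c1)[C@@H](c1ccc(O[Si](C)(C)C(C)(C)C)cc1)O2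
F12 | step 25 | (E)-alkenylboronic acid pinacol ester from F11 (as 43 with tert-butyldimethylsilyl ethers in place of methyl ethers) | CC1(C)OB(/C=C/c2ccc3c(c2)O[C@@H](c2ccc(O[Si](C)(C)C(C)(C)C)cc2)[C@@H]3c2cc(O[Si](C)(C)C(C)(C)C)cc3c2[C@H](c2cc(O[Si](C)(C)C(C)(C)C)cc(O[Si](C)(C)C(C)(C)C)c2)[C@@H](c2ccc(O[Si](C)(C)C(C)(C)C)cc2)O3)OC1(C)C
F13 | step 25 | nonakis(tert-butyldimethylsilyl) ether of the target | CC(C)(C)[Si](C)(C)Oc1ccc([C@H]2Oc3c(O[Si](C)(C)C(C)(C)C)cc(/C=C/c4ccc5c(c4)O[C@@H](c4ccc(O[Si](C)(C)C(C)(C)C)cc4)[C@@H]5c4cc(O[Si](C)(C)C(C)(C)C)cc5c4[C@H](c4cc(O[Si](C)(C)C(C)(C)C)cc(O[Si](C)(C)C(C)(C)C)c4)[C@@H](c4ccc(O[Si](C)(C)C(C)(C)C)cc4)O5)cc3[C@@H]2c2cc(O[Si](C)(C)C(C)(C)C)cc(O[Si](C)(C)C(C)(C)C)c2)cc1
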